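Slowness is what the earlier runs show first: after 8.00 min, Thursday's run still holds 75% of its substrate.

all flasks: substrate 0.40 M; free catalyst 20 mM

| charge | partner | remark | time |
|---|---|---|---|
| Thursday's | 0.29 M | run made earlier |  |
| Friday's | 0.51 M | run made earlier |  |
| Wednesday's | 0.65 M | run made earlier |  |
| blue | 0.420 M |  | 10 min |
| green | 0.550 M |  | 10 min |
| amber | 0.710 M |  | 10 min |

| run | time / min | substrate / % | product / % |
|---|---|---|---|
| Thursday's | 0.667 | 99 | 1 |
| Thursday's | 2.00 | 91 | 2 |
| Thursday's | 3.00 | 89 | 7 |
| Thursday's | 5.00 | 81 | 8 |
| Thursday's | 8.00 | 75 | 16 |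
| Friday's | 0.667 | 96 | 0 |
| Friday's | 2.00 | 87 | 3 |
| Friday's | 3.00 | 86 | 2 |
| Friday's | 5.00 | 85 | 9 |
| Friday's | 8.00 | 77 | 14 |
| Wednesday's | 0.667 | 96 | 1 |
| Wednesday's | 2.00 | 95 | 2 |
| Wednesday's | 3.00 | 89 | 5 |
| Wednesday's | 5.00 | 83 | 12 |
| Wednesday's | 8.00 | 74 | 11 |

(scatter of a reading: 2 percentage points)

1. part of the substrate that has reacted at the end, blue
2. part of the substrate that has reacted at the end, green
3. part of the substrate that has reacted at the end, amber
4. what raising the concentration of partner from its lowest to its highest value here does to the part of the substrate that has reacted (changes below 5 percentage points count as none) (no change / it falls / it rises)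

In blue, green and amber the substrate is charged below the partner, so, taking one partner per substrate, it is the limiting reagent, and I write its balance. What has left substrate counts as reacted, so I read the substrate column, although Thursday's run shows 16% product against 25.0% substrate lost.

But the partner does not show in that balance: at 8.00 min the substrate stands at 75%, 77% and 74% for partner at 0.29 M, 0.51 M and 0.65 M, a spread of 3 percentage points against a scatter of 2 points per reading. So I treat the loss as first order in substrate, with the partner left out. The 3 readings average 75.3%.

The logarithm of substrate charged over substrate remaining, divided by the time and by the catalyst charged, is my loss constant per catalyst, 1.77 M⁻¹ min⁻¹. The division is my assumption, since these runs all hold 20 mM. Over 10 min at 20 mM it gives 29.8% reacted in blue, green and amber alike.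

The forecast gives 30%, 30% and 30%, with no change, reading the loss as “effectively zero order in partner”.

The flask gives 30.8%, 31.3% and 31.7%, a change of 0.87 points across the partner range, less than 5 points, so no change.

    substrate + free catalyst → catalyst intermediate A (k = 0.0492 M⁻¹ s⁻¹)
    substrate + catalyst intermediate D ⇌ idle complex, settled at all times (K = 1.60 M⁻¹)
    partner + catalyst intermediate B → catalyst intermediate C (k = 0.206 M⁻¹ s⁻¹)
    catalyst intermediate D ⇌ catalyst intermediate E (K = 3.70, k = 0.0371 s⁻¹)
    substrate + by-product ⇌ idle adduct, settled at all times (K = 6.58 M⁻¹)
    catalyst intermediate E → free catalyst + product (k = 0.0413 s⁻¹)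
    catalyst intermediate A → catalyst intermediate B (k = 1.65 s⁻¹)
    catalyst intermediate C → by-product + catalyst intermediate D (k = 0.0467 s⁻¹)

At 10.0 min, blue holds 15.9% as product and 11.5% as idle adduct, and its answer lies 1 point above my 29.8%. Blue's answer moves by 5 points once its free catalyst falls to 16.4 mM. For a neighbour of blue with 12.0 mM of free catalyst, my constant gives 19.1%, and that neighbour stands at 19.4%.

The data come from a simulation for substances that don't exist.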